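## Retrosynthetic overview

1. Target 34 ← 15-alcohol 33 (MnO2) ← 15-acetate 32, where a lipase removes only the primary allylic acetate in the presence of the 6-acetate, the angelate and the lactone ← 9-alcohol 29 + angelic acid; the acrolein unit is the isopropenyl group, oxidised late (ene-chlorination, acetate).
2. α-Methylene lactone ← Eschenmoser methylenation of the saturated cis-lactone; 6β-oxygen ← C6 ketone, reduced under direction of the free 8α-OH (Evans–Saksena) while the lactone is temporarily opened as an amide.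
3. Lactone ring B ← intramolecular carboxylate SN2 on an 8β-bromo-9-ketone (forces the cis fusion); 9α-OH ← hydride reduction of the C9 ketone.
4. C7 acetic arm ← malonate Michael addition/Krapcho on the enone; quaternary C10 ← methylation, then formaldehyde aldol (CH2OH → CHO → vinyl).
5. Ring A (the carbocycle) is bought as quinone monoketal 1 and desymmetrised by [Rh(cod)2]BF4/(R)-BINAP-catalysed isopropenyl 1,4-addition (first stereocentre, C5). Ring order: A from the start; B closed in step 9, opened in step 12, re-closed in step 14.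

Assumption/convention: the SMILES is taken as the absolute configuration; positions use elemanolide numbering of the target (ring C5–C10; C10 bears CH3 and the C1=C2 vinyl; C5 bears C4(=C3)–C15; C7 bears C11(=C13)–C12(=O)–O–C8); β = ring face of the C10 methyl, α = the opposite face. The route is a proposal from precedent; it has not been run.

## Route

Step 1
Reactants: 1 4,4-dimethoxycyclohexa-2,5-dien-1-one; 2 potassium trifluoro(prop-1-en-2-yl)borate
Product: 3 (5R)-4,4-dimethoxy-5-(prop-1-en-2-yl)cyclohex-2-en-1-one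
Conditions: [Rh(cod)2]BF4 (3 mol %), (R)-BINAP (3.3 mol %), Et3N (1 equiv), 2 (1.1 equiv), toluene/H2O 20:1, 25 °C
Reagents that add atoms: none
Why: Hayashi–Miyaura-type asymmetric 1,4-addition of an alkenylborate (known for isopropenyl on quinone monoketals), in which the [Rh(cod)2]BF4/(R)-BINAP catalyst selects one enantiotopic enone face of the achiral dienone and so sets C5 (isopropenyl β) as the first stereocentre.

Step 2
Reactants: 3 (5R)-4,4-dimethoxy-5-(prop-1-en-2-yl)cyclohex-2-en-1-one
Product: 4 10-methyl enone (4,4-dimethoxy-6-methyl-5-(prop-1-en-2-yl)cyclohex-2-en-1-one, C10 epimers, trans major)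
Conditions: LiN(i-Pr)2, THF, −78 °C; MeI, −78 → −20 °C
Reagents that add atoms: iodomethane, CI
Why: Kinetic α′-enolate alkylation at C10, the only enolisable carbon (C6 is a ketal); the new centre is re-enolised in step 3, so its configuration does not matter, and base never threatens aromatisation.

Step 3
Reactants: 4 10-methyl enone
Product: 5 10α-(hydroxymethyl)-10β-methyl-5β-isopropenyl-6,6-dimethoxycyclohex-7-en-9-one
Conditions: LiN(i-Pr)2, THF, −78 °C; monomeric CH2O (THF solution), −78 °C; aq. NH4Cl
Reagents that add atoms: formaldehyde, C=O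
Why: Aldol reaction of the tetrasubstituted lithium enolate with formaldehyde, which enters anti to the neighbouring C5 isopropenyl group and so fixes the quaternary C10 with CH2OH α and CH3 β (cis to the C5 side chain).

Step 4
Reactants: 5 10α-(hydroxymethyl) enone
Product: 6 10α-formyl-10β-methyl-5β-isopropenyl-6,6-dimethoxycyclohex-7-en-9-one
Conditions: Dess–Martin periodinane, NaHCO3, CH2Cl2, 0 °C → rt
Reagents that add atoms: none
Why: Buffered Dess–Martin oxidation of a neopentyl primary alcohol; the product is a non-enolisable keto aldehyde (C10 quaternary) and the ketal, enone and isopropenyl group are inert.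

Step 5
Reactants: 6 10α-formyl enone
Product: 7 6,6-dimethoxy-10β-methyl-10α-vinyl-5β-isopropenylcyclohex-7-en-9-one
Conditions: Ph3PCH3Br, KN(SiMe3)2, THF, 0 °C; then 6, −78 → 0 °C
Reagents that add atoms: methyltriphenylphosphonium bromide, C[P+](c1ccccc1)(c1ccccc1)c1ccccc1.[Br-]
Why: Wittig methylenation, chemoselective for the aldehyde over the hindered conjugated ketone, gives the angular vinyl group with C10 unchanged.

Step 6
Reactants: 7 10α-vinyl enone; 8 dimethyl malonate
Product: 9 7α-[bis(methoxycarbonyl)methyl]-6,6-dimethoxy-10β-methyl-10α-vinyl-5β-isopropenylcyclohexan-9-one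
Conditions: 8 (3 equiv), NaOMe (0.3 equiv), MeOH, 0 °C → rt
Reagents that add atoms: none
Why: Michael addition in which malonate attacks the enone β-carbon C7 axially and anti to the C5 substituent (the 3,5-trans rule for 5-substituted cyclohexenones), setting the C7 arm α; the protic medium protonates the adduct quickly and keeps the addition under kinetic control.

Step 7
Reactants: 9 malonate adduct
Product: 10 methyl (9-oxo-6,6-dimethoxy-10β-methyl-10α-vinyl-5β-isopropenylcyclohex-7α-yl)acetate
Conditions: LiCl, H2O, DMSO, 140 °C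
Reagents that add atoms: none
Why: Krapcho dealkoxycarbonylation under neutral conditions, which spare the ketal and touch no stereocentre (the trans-divinylcyclohexane is the stable side of the Cope equilibrium).

Step 8
Reactants: 10 keto ester
Product: 11 (9-oxo-6,6-dimethoxy-10β-methyl-10α-vinyl-5β-isopropenylcyclohex-7α-yl)acetic acid
Conditions: LiOH·H2O, THF/MeOH/H2O, rt; cold 1 M HCl to pH 4–5
Reagents that add atoms: lithium hydroxide, [Li+].[OH-]
Why: Ester saponification; C7 is not α to a carbonyl and cannot epimerise, and the cold, weakly acidic work-up spares the ketal.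

Step 9
Reactants: 11 keto acid
Product: 14 6,6-dimethoxy-9-oxo-8α,12-lactone (cis-fused γ-lactone; C7–C11 α and C8–O α), via bis(trimethylsilyl) derivative 12 (not isolated), via 8β-bromo ketone silyl ester 13 (not isolated)
Conditions: LiN(SiMe3)2 (2.2 equiv), Me3SiCl, THF, −78 → 0 °C; N-bromosuccinimide, THF, −78 °C; NaHCO3, DMF/H2O, rt
Reagents that add atoms: none
Why: Regiospecific silyl enol ether formation (C8 is the only enolisable carbon), bromination anti to the C7 arm, then intramolecular SN2 displacement of the α-bromo ketone by the carboxylate with inversion, which can only deliver the cis-fused lactone with C8–O α (a cis bromide epimerises through the enol and funnels to the same product).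

Step 10
Reactants: 14 keto lactone
Product: 15 9α-hydroxy-6,6-dimethoxy-8α,12-lactone
Conditions: LiBH(s-Bu)3, THF, −78 °C; AcOH quench at −78 °C
Reagents that add atoms: none
Why: Diastereoselective hydride reduction in which the bulky borohydride attacks C9 from the β face — anti to the adjacent C8–O bond (Felkin–Anh polar model), on the convex face of the cis-fused bicycle and away from the axial C11 — giving the 9α-alcohol cis to O8; the lactone is not reduced at −78 °C.

Step 11
Reactants: 15 9α-hydroxy lactone
Product: 16 9α-(methoxymethoxy)-6,6-dimethoxy-8α,12-lactone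
Conditions: MeOCH2Cl, i-Pr2NEt, Bu4NI (cat.), CH2Cl2, 40 °C
Reagents that add atoms: chloromethyl methyl ether, COCCl
Why: O-alkylation of the hindered alcohol with the reactive α-chloro ether under amine base (no acid, so the ketal is safe), giving an acetal ether that cannot migrate to O8 when the lactone is opened.

Step 12
Reactants: 16 MOM-protected lactone
Product: 17 8α-hydroxy amide (7α-CH2CONMe2, 9α-OCH2OMe, 6,6-dimethoxy)
Conditions: Me2NH (2 M in THF, excess), 50 °C, sealed tube
Reagents that add atoms: dimethylamine, CNC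
Why: Lactone aminolysis frees the 8α-hydroxyl (C–O bond untouched) as a directing group and gives a tertiary amide that does not re-lactonise under neutral conditions.

Step 13
Reactants: 17 hydroxy amide ketal
Product: 18 6-oxo-8α-hydroxy amide
Conditions: PPTS (cat.), acetone/H2O 10:1, rt
Reagents that add atoms: water, O
Why: Mild acid-catalysed ketal hydrolysis that leaves the MOM ether and the amide intact; the β-hydroxy ketone (C5 and C7 are now α to the carbonyl) is used at once to avoid dehydration or epimerisation.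

Step 14
Reactants: 18 6-oxo-8α-hydroxy amide
Product: 20 6β-hydroxy-9α-(methoxymethoxy)-8α,12-lactone, via anti-diol amide 19 (not isolated)
Conditions: Me4NBH(OAc)3, MeCN/AcOH 1:1, −20 → 0 °C; then 45 °C
Reagents that add atoms: none
Why: Evans–Saksena hydroxyl-directed reduction, in which the C8 alkoxy(acetoxy)borohydride delivers hydride intramolecularly to the α face of C6 and gives the 1,3-anti diol (6β-OH); warming in AcOH then closes the cis-fused γ-lactone at O8 by N→O acyl transfer, which is faster and more stable than the trans-fused alternative at O6.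

Step 15
Reactants: 20 6β-hydroxy lactone
Product: 21 6β-(triethylsilyloxy)-9α-(methoxymethoxy)-8α,12-lactone
Conditions: Et3SiOTf, 2,6-lutidine, CH2Cl2, −78 °C
Reagents that add atoms: triethylsilyl trifluoromethanesulfonate, CC[Si](CC)(CC)OS(=O)(=O)C(F)(F)F
Why: Silyl triflate silylation of the hindered secondary alcohol, so that no alkoxide sits next to the lactone during the enolate step (prevents translactonisation).

Step 16
Reactants: 21 silyl-protected lactone
Product: 24 11(13)-methylene-6β-(triethylsilyloxy)-9α-(methoxymethoxy)-8α,12-lactone, via Mannich base 22 (not isolated), via trimethylammonium iodide 23 (not isolated)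
Conditions: LiN(i-Pr)2, THF, −78 °C; CH2=NMe2+ I−, −78 °C → rt; MeI, MeOH, rt; aq. NaHCO3, EtOAc, rt
Reagents that add atoms: N,N-dimethylmethyleneiminium iodide (Eschenmoser's salt), C=[N+](C)C.[I-]
Why: Eschenmoser methylenation (lactone enolate Mannich reaction, N-methylation, E1cB elimination of trimethylamine), done while no other ester and no C6 ketone is present; C7 carries no leaving group, so the enolate cannot eliminate.

Step 17
Reactants: 24 methylene lactone silyl ether
Product: 25 6β-hydroxy-11(13)-methylene-9α-(methoxymethoxy)-8α,12-lactone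
Conditions: HF·pyridine, pyridine, THF, 0 °C
Reagents that add atoms: none
Why: Fluoride-mediated cleavage of the triethylsilyl ether under buffered conditions that leave the MOM acetal, the methylene lactone and both alkenes untouched.

Step 18
Reactants: 25 6β-alcohol
Product: 26 6β-acetoxy-11(13)-methylene-9α-(methoxymethoxy)-8α,12-lactone
Conditions: Ac2O, DMAP (cat.), pyridine, CH2Cl2, rt
Reagents that add atoms: acetic anhydride, CC(=O)OC(C)=O
Why: DMAP-catalysed acylation of the only free hydroxyl installs the C6 acetate of the target with retention.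

Step 19
Reactants: 26 6β-acetate
Product: 27 15-chloride (C5β–C(=CH2)CH2Cl; otherwise as 26)
Conditions: Ca(OCl)2, solid CO2, CH2Cl2/H2O, 0 °C
Reagents that add atoms: calcium hypochlorite, [Ca+2].[O-]Cl.[O-]Cl
Why: Ene-type allylic chlorination by HOCl, selective for the electron-rich 1,1-disubstituted isopropenyl group (hydrogen taken from the methyl); the C10 vinyl has no allylic hydrogen and the methylene lactone is electron-poor.

Step 20
Reactants: 27 15-chloride
Product: 28 6β,15-diacetoxy-11(13)-methylene-9α-(methoxymethoxy)-8α,12-lactone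
Conditions: KOAc, 18-crown-6 (cat.), DMF, 50 °C
Reagents that add atoms: potassium acetate, [K+].CC(=O)[O-]
Why: SN2 displacement of the primary allylic chloride by acetate, too weak a Michael donor to attack the methylene lactone.

Step 21
Reactants: 28 MOM-protected diacetate
Product: 29 6β,15-diacetoxy-9α-hydroxy-11(13)-methylene-8α,12-lactone
Conditions: Me2BBr, CH2Cl2, −78 °C; aq. NaHCO3
Reagents that add atoms: none
Why: Lewis-acid cleavage of the MOM acetal by the bromoborane at low temperature, which tolerates acetates, the lactone and alkenes and leaves C9 untouched.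

Step 22
Reactants: 29 9α-alcohol; 30 angelic acid ((Z)-2-methylbut-2-enoic acid)
Product: 32 9α-angeloyloxy-6β,15-diacetoxy-11(13)-methylene-8α,12-lactone, via mixed anhydride 31 (not isolated)
Conditions: 30, 2,4,6-Cl3C6H2COCl, Et3N, toluene, rt; then 29, 75 °C
Reagents that add atoms: none
Why: Yamaguchi-type mixed-anhydride esterification run without a nucleophilic catalyst, the variant developed for angelates of hindered alcohols; attack at the less hindered angeloyl carbonyl keeps the Z geometry and puts the ester on the last free hydroxyl.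

Step 23
Reactants: 32 angelate diacetate
Product: 33 9α-angeloyloxy-6β-acetoxy-15-hydroxy-11(13)-methylene-8α,12-lactone
Conditions: lipase (Candida antarctica lipase B, immobilised), n-BuOH, t-BuOMe, 30 °C
Reagents that add atoms: none
Why: Enzymatic transesterification in which the serine hydrolase accepts only the unhindered primary allylic acetate, while the secondary C6 acetate, the angelate and the lactone are too hindered for the active site; this neutral differentiation of four ester groups is what the end game rests on.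

Step 24
Reactants: 33 15-alcohol
Product: 34 target
Conditions: MnO2 (activated), CH2Cl2, rt
Reagents that add atoms: none
Why: MnO2 oxidation of the primary allylic alcohol stops at the α-substituted acrolein and touches no ester, lactone or stereocentre.

## Compound list

1 | 4,4-dimethoxycyclohexa-2,5-dien-1-one | COC1(OC)C=CC(=O)C=C1 | starting material
2 | potassium trifluoro(prop-1-en-2-yl)borate | [K+].C=C(C)[B-](F)(F)F | starting material
3 | (5R)-4,4-dimethoxy-5-(prop-1-en-2-yl)cyclohex-2-en-1-one (C9 ketone, C7=C8, C6 ketal, 5β-isopropenyl) | C1C(=O)C=CC(OC)(OC)[C@H]1C(C)=C | intermediate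
4 | 10-methyl enone, C10 epimers (trans, 10α-CH3, drawn) | C[C@@H]1C(=O)C=CC(OC)(OC)[C@H]1C(C)=C | intermediate
5 | 10α-(hydroxymethyl)-10β-methyl-5β-isopropenyl-6,6-dimethoxycyclohex-7-en-9-one | OC[C@]1(C)C(=O)C=CC(OC)(OC)[C@H]1C(C)=C | intermediate
6 | 10α-formyl-10β-methyl-5β-isopropenyl-6,6-dimethoxycyclohex-7-en-9-one | O=C[C@]1(C)C(=O)C=CC(OC)(OC)[C@H]1C(C)=C | intermediate
7 | 6,6-dimethoxy-10β-methyl-10α-vinyl-5β-isopropenylcyclohex-7-en-9-one | C=C[C@]1(C)C(=O)C=CC(OC)(OC)[C@H]1C(C)=C | intermediate
8 | dimethyl malonate | COC(=O)CC(=O)OC | starting material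
9 | 7α-[bis(methoxycarbonyl)methyl] ketone (Michael adduct) | C=C[C@]1(C)C(=O)C[C@H](C(C(=O)OC)C(=O)OC)C(OC)(OC)[C@H]1C(C)=C | intermediate
10 | keto ester, 7α-CH2CO2Me | C=C[C@]1(C)C(=O)C[C@H](CC(=O)OC)C(OC)(OC)[C@H]1C(C)=C | intermediate
11 | keto acid, 7α-CH2CO2H | C=C[C@]1(C)C(=O)C[C@H](CC(=O)O)C(OC)(OC)[C@H]1C(C)=C | intermediate
12 | trimethylsilyl ester of the C8=C9 trimethylsilyl enol ether of 11 | C=C[C@]1(C)C(O[Si](C)(C)C)=C[C@H](CC(=O)O[Si](C)(C)C)C(OC)(OC)[C@H]1C(C)=C | intermediate (not isolated)
13 | trimethylsilyl ester of the 8β-bromo-9-keto acid | C=C[C@]1(C)C(=O)[C@@H](Br)[C@H](CC(=O)O[Si](C)(C)C)C(OC)(OC)[C@H]1C(C)=C | intermediate (not isolated)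
14 | 6,6-dimethoxy-9-oxo-8α,12-lactone (cis-fused) | C=C[C@]1(C)C(=O)[C@@H]2OC(=O)C[C@@H]2C(OC)(OC)[C@H]1C(C)=C | intermediate
15 | 9α-hydroxy-6,6-dimethoxy-8α,12-lactone | C=C[C@]1(C)[C@H](O)[C@@H]2OC(=O)C[C@@H]2C(OC)(OC)[C@H]1C(C)=C | intermediate
16 | 9α-(methoxymethoxy)-6,6-dimethoxy-8α,12-lactone | C=C[C@]1(C)[C@H](OCOC)[C@@H]2OC(=O)C[C@@H]2C(OC)(OC)[C@H]1C(C)=C | intermediate
17 | 8α-hydroxy-9α-(methoxymethoxy)-6,6-dimethoxy N,N-dimethylamide (7α-CH2CONMe2) | C=C[C@]1(C)[C@H](OCOC)[C@H](O)[C@H](CC(=O)N(C)C)C(OC)(OC)[C@H]1C(C)=C | intermediate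
18 | 6-oxo-8α-hydroxy-9α-(methoxymethoxy) amide | C=C[C@]1(C)[C@H](OCOC)[C@H](O)[C@H](CC(=O)N(C)C)C(=O)[C@H]1C(C)=C | intermediate
19 | 6β,8α-dihydroxy-9α-(methoxymethoxy) amide | C=C[C@]1(C)[C@H](OCOC)[C@H](O)[C@H](CC(=O)N(C)C)[C@@H](O)[C@H]1C(C)=C | intermediate (not isolated)
20 | 6β-hydroxy-9α-(methoxymethoxy)-8α,12-lactone | C=C[C@]1(C)[C@H](OCOC)[C@@H]2OC(=O)C[C@@H]2[C@@H](O)[C@H]1C(C)=C | intermediate
21 | 6β-(triethylsilyloxy)-9α-(methoxymethoxy)-8α,12-lactone | C=C[C@]1(C)[C@H](OCOC)[C@@H]2OC(=O)C[C@@H]2[C@@H](O[Si](CC)(CC)CC)[C@H]1C(C)=C | intermediate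
22 | 11-(dimethylaminomethyl) lactone (Mannich base, C11 epimers) | C=C[C@]1(C)[C@H](OCOC)[C@@H]2OC(=O)C(CN(C)C)[C@@H]2[C@@H](O[Si](CC)(CC)CC)[C@H]1C(C)=C | intermediate (not isolated)
23 | 11-(trimethylammoniomethyl) lactone iodide | C=C[C@]1(C)[C@H](OCOC)[C@@H]2OC(=O)C(C[N+](C)(C)C)[C@@H]2[C@@H](O[Si](CC)(CC)CC)[C@H]1C(C)=C.[I-] | intermediate (not isolated)
24 | 11(13)-methylene-6β-(triethylsilyloxy)-9α-(methoxymethoxy)-8α,12-lactone | C=C[C@]1(C)[C@H](OCOC)[C@@H]2OC(=O)C(=C)[C@@H]2[C@@H](O[Si](CC)(CC)CC)[C@H]1C(C)=C | intermediate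
25 | 6β-hydroxy-11(13)-methylene-9α-(methoxymethoxy)-8α,12-lactone | C=C[C@]1(C)[C@H](OCOC)[C@@H]2OC(=O)C(=C)[C@@H]2[C@@H](O)[C@H]1C(C)=C | intermediate
26 | 6β-acetoxy-11(13)-methylene-9α-(methoxymethoxy)-8α,12-lactone | C=C[C@]1(C)[C@H](OCOC)[C@@H]2OC(=O)C(=C)[C@@H]2[C@@H](OC(C)=O)[C@H]1C(C)=C | intermediate
27 | 15-chloro compound (C5β–C(=CH2)CH2Cl) | C=C[C@]1(C)[C@H](OCOC)[C@@H]2OC(=O)C(=C)[C@@H]2[C@@H](OC(C)=O)[C@H]1C(=C)CCl | intermediate
28 | 6β,15-diacetoxy-9α-(methoxymethoxy) methylene lactone | C=C[C@]1(C)[C@H](OCOC)[C@@H]2OC(=O)C(=C)[C@@H]2[C@@H](OC(C)=O)[C@H]1C(=C)COC(C)=O | intermediate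
29 | 6β,15-diacetoxy-9α-hydroxy methylene lactone | C=C[C@]1(C)[C@H](O)[C@@H]2OC(=O)C(=C)[C@@H]2[C@@H](OC(C)=O)[C@H]1C(=C)COC(C)=O | intermediate
30 | angelic acid, (Z)-2-methylbut-2-enoic acid | C/C=C(/C)C(=O)O | starting material
31 | angelic 2,4,6-trichlorobenzoic anhydride | C/C=C(/C)C(=O)OC(=O)c1c(Cl)cc(Cl)cc1Cl | intermediate (not isolated)
32 | 9α-angeloyloxy-6β,15-diacetoxy methylene lactone | C=C[C@]1(C)[C@H](OC(=O)/C(C)=C\C)[C@@H]2OC(=O)C(=C)[C@@H]2[C@@H](OC(C)=O)[C@H]1C(=C)COC(C)=O | intermediate
33 | 9α-angeloyloxy-6β-acetoxy-15-hydroxy methylene lactone | C=C[C@]1(C)[C@H](OC(=O)/C(C)=C\C)[C@@H]2OC(=O)C(=C)[C@@H]2[C@@H](OC(C)=O)[C@H]1C(=C)CO | intermediate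
34 | CNP0252310.2 (9α-angeloyloxy-6β-acetoxy-15-oxo-elema-1,3,11(13)-trien-8α,12-olide) | C=C[C@]1(C)[C@H](OC(=O)/C(C)=C\C)[C@@H]2OC(=O)C(=C)[C@@H]2[C@@H](OC(C)=O)[C@H]1C(=C)C=O | target

## Step count and risks

Total steps: 24. Longest linear sequence: 24 steps (1 → 34; 2, 8 and 30 each enter in one step).

Three steps most likely to fail:

Step 6 (malonate Michael addition). The β-carbon sits next to the ketal carbon, and any reversibility would erode the trans (7α) selectivity. The fallback sets out from 7 and comes back at 10. A Mukaiyama–Michael addition of 1-(tert-butyldimethylsilyloxy)-1-methoxyethene to 7 (catalytic LiClO4, Et2O/CH2Cl2, −40 °C) transfers the acetate unit irreversibly, again by axial attack anti to the C5 group. It gives the tert-butyldimethylsilyl enol ether of the keto ester F1, and HF·pyridine desilylation returns keto ester 10 without malonate or Krapcho step.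

Step 14 (directed reduction and re-lactonisation). Hydride delivery needs the C8–O bond axial, the β-hydroxy ketone 18 can dehydrate, and ring closure could choose O6.

Step 22 (angeloylation). The 9α-hydroxyl is neopentyl-like and flanked by the lactone oxygen, and angelates isomerise to tiglates under forcing acylation. The fallback sets out from 29 and comes back at 32, building the angelate on the molecule. Esterification with 2-[bis(2,2,2-trifluoroethoxy)phosphoryl]propanoic acid (DCC, CH2Cl2; the phosphono-ketene formed on activation acylates hindered alcohols) gives the 9α-phosphonopropionate F2. A Still–Gennari olefination with acetaldehyde (KN(SiMe3)2, 18-crown-6, THF, −78 °C) then creates the Z-trisubstituted enoate, i.e. 32.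

## Further compounds

F1 | step 6 | tert-butyldimethylsilyl enol ether (C8=C9) of keto ester 10 | C=C[C@]1(C)C(O[Si](C)(C)C(C)(C)C)=C[C@H](CC(=O)OC)C(OC)(OC)[C@H]1C(C)=C
F2 | step 22 | 9α-{2-[bis(2,2,2-trifluoroethoxy)phosphoryl]propanoyloxy}-6β,15-diacetoxy methylene lactone | C=C[C@]1(C)[C@H](OC(=O)C(C)P(=O)(OCC(F)(F)F)OCC(F)(F)F)[C@@H]2OC(=O)C(=C)[C@@H]2[C@@H](OC(C)=O)[C@H]1C(=C)COC(C)=O
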